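Count E, D, X and Q together, one Q as two, and Thursday's readings of this flask still sum to 100% at 3.00 d, so each E lost can be looked for in a product.

all flasks: E 20 mM; L 0.64 mM (held)

| charge | remark | time |
|---|---|---|
| Thursday's | the very flask that is asked about, followed so far |  |
| flask |  | 10 d |

Thursday's run (percent of the E charged)

| time / d | D / % | Q / % | E / % | X / % |
|---|---|---|---|---|
| 0.250 | 0.9 | 0 | 96.1 | 2.1 |
| 0.500 | 1.9 | 0.2 | 92.5 | 5.2 |
| 1.25 | 2.9 | 1.9 | 81.0 | 13.9 |
| 3.00 | 6.4 | 5.0 | 57.5 | 31.5 |

(scatter of a reading: 0.3 percentage points)

- the species in which most of what was charged as E, at 10 d sits (E / D / Q / X)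
- the largest share itself, whichever of these holds it, in percent of the E charged

So you can ask what share of the lost E sits in X. Call this the X share, X divided by the E consumed 74.1%, the selectivity for X. It reads 73.2% at 1.25 d and 74.1% at 3.00 d, so freeze it, and the question becomes how much E is left.

A straight line through the last two readings of E reaches zero at 7.28 d, earlier than the asked 10 d, which puts X at 74.1%. That line is the weak link, so reforge it: take a constant fractional loss from those same readings, 0.196 d⁻¹. Then you reckon E at 14.6% at 10 d, and your X is 63.3%.

The forecast, higher than your figure, names X at 68%, holding that “X shows no sign of being consumed”.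

The flask gives X at 51.6%, with E at 21.2%. Left until 100 d, the flask holds X at 21.1%. The frozen X share on the E actually consumed gives 58.4%, more than the flask holds by 6.8 percentage points, and the share in the flask stands at 65.5% at 10 d. What runs, with J the dissolved L:

    E + J ⇌ D (K = 710 M⁻¹, k = 830 M⁻¹ h⁻¹)
    E + J ⇌ X (K = 3800 M⁻¹, k = 510 M⁻¹ h⁻¹)
    E + D → Q (k = 0.680 M⁻¹ h⁻¹)
    L ⇌ J, rate k4*(csat - [J]) (kL = 0.200 h⁻¹)

Read the same flask at 2.5 d, where E is 63.8%: the X share gives 26.8%, and the computed X is 26.8%.

The readings stem from a simulated flask on assumed constants.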